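You have 3 questions about one flask, and the readings can carry you to 1 of them. Catalyst J turns D into L and Q.

| flask | D | J | remark | time |
|---|---|---|---|---|
| east | 0.050 M | 7.5 mol% | run made earlier |  |
| south-east | 0.050 M | 11 mol% | run made earlier |  |
| west | 0.10 M | 15 mol% | run made earlier |  |
| flask | 0.050 M | 15 mol% |  | 1.0 h |

- east (time / min: L / %, Q / %, D / %): 10.0: 16.7, 8.4, 15.9; 20.0: 13.5, 10.9, 17.5; 30.0: 14.6, 13.4, 15.4; 40.0: 14.7, 15.2, 15.8; 50.0: 14.0, 14.0, 17.8; 60.0: 14.7, 15.7, 16.4
- south-east (time / min: L / %, Q / %, D / %): 10.0: 14.9, 9.3, 20.1; 20.0: 13.0, 11.9, 16.8; 30.0: 14.2, 13.3, 17.1; 40.0: 13.4, 13.8, 16.5; 50.0: 11.8, 13.9, 15.7; 60.0: 14.4, 16.4, 14.2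
- west (time / min: L / %, Q / %, D / %): 5.00: 15.9, 10.3, 17.9; 10.0: 16.1, 11.5, 17.7; 15.0: 15.7, 14.6, 16.8; 30.0: 14.1, 17.1, 15.5; 60.0: 13.4, 18.2, 15.4

(standard deviation of a reading: 1 percentage point)

* share of L in L plus Q at 4.0 s
* share of L in L plus Q at 2.0 min
* share of L in L plus Q at 1.0 h

Run the west flask slowly. At its first reading, 5.00 min, D is down to 17.9 %, L stands at 15.9 % and Q at 10.3 %. Together these make 44.1 % of the charge, so an unseen pool holds the rest, and the fast fall of D in the west flask lies before the first sample. By 60.0 min, D has drifted to 15.4 % and L to 13.4 %, while Q has climbed to 18.2 %. Q is slowing, though: it gains 2.5 percentage points from 15.0 min to 30.0 min, then 1.1 points in the longer stretch to 60.0 min.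

My supposition is that J is fading. If Q's rate goes with J and J's loss with J squared, dividing one rate by the other removes time, and, while the pool feeding Q stands at a like percentage of the charge, Q in percent follows the product of charged J molarity and elapsed time. The flask's 1.0 h then corresponds to 30.0 min in the west run: this is the matched time, the west moment with the same product. As a test, east at 60.0 min matches west at 15.0 min, and their Q readings are 15.7 % and 14.6 %, apart by about the scatter. West at the matched time reads L 14.1 % and Q 17.1 %, so I commit to a share of 45.2 % at the flask's hour. The flask's 2.0 min matches 1.00 min, before any west reading, so the rule gives nothing there.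

The forecast says 78 %, 72 % and 46 %, its earliest value “uncertain if Q forms sequentially”. The flask gives 99.1 %, 80.5 % and 44.8 %.

    D ⇌ Z (K = 2.16, k = 0.0384 /s)
    D + J ⇌ J + L (K = 0.834, k = 2.75 /M/s)
    J + Z → J + Q (k = 0.320 /M/s)
    2 J → E (k = 1.43 /M/s)
    Z ⇌ X (K = 0.550, k = 0.0505 /s)

In the flask, J's first half-life by pairing into E, by this step alone, is 0.777 min, far shorter than the 1.0 h run, and at 1.00 h J stands at 1.28 % of its charge and E at 98.7 %. West at the matched 30.0 min read 45.2 %, against the flask's 44.8 %.

The neighbour flask with 6 mol% of J, at 1.0 h, matches east at 48.0 min, between east readings whose shares are 49.2 % and 50.0 %. That neighbour computes to 49.5 %.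

(The earlier runs and the new flask stem from a simulated flask with constants of no real substance; the scatter is artificial.)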